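**Plan**
- Cuts in the 7‑methoxyflavonol (unit 1): the aryl ether O1–C8a of ring C lies ortho to the C4 carbonyl on ring A, so it is an SNAr bond. The 5‑OH/7‑OMe pair maps onto the ortho and para fluorines of a 2,4,6‑trifluorobenzoyl ring A. Further cuts are C2–C3 (aldol) and the diaryl ether O–C4′ (SNAr).
- The 5,7‑dihydroxyflavonol (unit 2) is cut the same way (O1–C8a, C5–O, C7–O, C2–C3). One fluorinated ketone, 7, therefore supplies C3, C4 and ring A of both halves.
- Forward: diaryl ether 3 joins the two B rings first, with an aldehyde on the unit‑1 side and a methyl ester on the unit‑2 side. Aldol with 7 and oxidation give diketone 10, ring C of unit 1 closes by fluoride displacement, then 7‑F → OMe and 5‑F → OBn.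
- The ester becomes the acyl chloride, which C‑acylates the magnesium enolate of a second molecule of 7. Ring C of unit 2 closes likewise, both fluorides become benzyl ethers, and hydrogenolysis of six benzyl ethers ends the route.
- Stereochemistry: the target is achiral with no stereocentre. The sp3 centres of aldol 9 and diketones 10 and 17 are uncontrolled and vanish on oxidation and ring closure.

Key step: step 5

Remark: compounds 9, 10 and 17 are racemic (9 a diastereomer mixture) and are drawn without configuration; 2 and 5 are taken as catalogue items (2 is otherwise one benzylation away from 4‑fluoro‑3‑hydroxybenzaldehyde).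

**Step 1**
Reactants: 1 methyl vanillate (methyl 4‑hydroxy‑3‑methoxybenzoate); 2 3‑(benzyloxy)‑4‑fluorobenzaldehyde
Product: 3 methyl 4‑[2‑(benzyloxy)‑4‑formylphenoxy]‑3‑methoxybenzoate
Conditions: K2CO3, DMSO, 110 °C, N2
Reagents that add atoms: none
Why: SNAr (addition–elimination) of the single phenoxide on the single fluoride para to the formyl group; with one phenol, one fluoride and no enolisable carbonyl, neither regiochemistry nor aldol chemistry can interfere.

**Step 2**
Reactants: 4 1,3,5‑trifluorobenzene; 5 2‑(benzyloxy)‑N‑methoxy‑N‑methylacetamide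
Product: 7 2‑(benzyloxy)‑1‑(2,4,6‑trifluorophenyl)ethan‑1‑one, via aryllithium 6 (not isolated)
Conditions: n‑BuLi, THF, −78 °C; then 5, −78 → −50 °C; aq. NH4Cl quench cold
Reagents that add atoms: none
Why: Deprotonation between two fluorines (ortho‑lithiation) followed by Weinreb ketone synthesis; the chelated tetrahedral adduct stops at the ketone and the low temperature keeps the aryllithium from losing LiF to an aryne.

**Step 3**
Reactants: 7 2‑(benzyloxy)‑1‑(2,4,6‑trifluorophenyl)ethan‑1‑one; 3 methyl 4‑[2‑(benzyloxy)‑4‑formylphenoxy]‑3‑methoxybenzoate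
Product: 9 methyl 4‑{2‑(benzyloxy)‑4‑[2‑(benzyloxy)‑1‑hydroxy‑3‑oxo‑3‑(2,4,6‑trifluorophenyl)propyl]phenoxy}‑3‑methoxybenzoate (racemic diastereomer mixture), via lithium enolate 8 (not isolated)
Conditions: LiN(SiMe3)2, THF, −78 °C; then 3, −78 °C; AcOH quench at −78 °C
Reagents that add atoms: none
Why: Lithium enolate aldol addition of the chelated Z‑enolate (the only enolisable site) to the non‑enolisable aldehyde, at a temperature too low for ester attack or fluoride displacement; the two new stereocentres are not controlled because steps 4 and 5 erase them.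

**Step 4**
Reactants: 9 the aldol adduct
Product: 10 methyl 4‑{2‑(benzyloxy)‑4‑[2‑(benzyloxy)‑3‑oxo‑3‑(2,4,6‑trifluorophenyl)propanoyl]phenoxy}‑3‑methoxybenzoate (racemic)
Conditions: Dess–Martin periodinane, CH2Cl2, 0 °C → rt
Reagents that add atoms: none
Why: Dess–Martin oxidation of a β‑hydroxy ketone to the 1,3‑diketone under near‑neutral conditions that avoid retro‑aldol and leave the benzyl ethers, the ester and the aryl fluorides untouched.

**Step 5**
Reactants: 10 the 2‑benzyloxy‑1‑(2,4,6‑trifluorophenyl)‑1,3‑diketone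
Product: 11 methyl 4‑{2‑(benzyloxy)‑4‑[3‑(benzyloxy)‑5,7‑difluoro‑4‑oxo‑4H‑chromen‑2‑yl]phenoxy}‑3‑methoxybenzoate
Conditions: K2CO3, dry DMF (0.05 M), rt → 50 °C
Reagents that add atoms: none
Why: K2CO3 removes the only acidic C–H (C2 of the diketone), and the enolate oxygen on the ring‑B side adds to a fluorine‑bearing ortho carbon of the trifluorobenzoyl ring, giving a Meisenheimer adduct whose charge rests on the C4 carbonyl and is further stabilised by the two remaining fluorines; loss of fluoride forms O1–C8a and the pyran‑4‑one (intramolecular SNAr). The closest known reaction is the carbonate‑mediated cyclisation of 1‑(2‑fluoroaryl)‑1,3‑diketones to chromones and flavones. Ring C closes as a six‑membered ring by O‑attack at a trigonal aromatic carbon (formally 6‑exo‑trig with respect to the C8–C8a bond of the arene), since attack through carbon or through the other oxygen would need a four‑membered ring. No stereocentre is formed and the racemic C2 centre of 10 becomes sp2. The step needs ortho‑over‑para and intra‑over‑intermolecular selectivity: only the ortho carbons are within reach of the tethered oxygen, the two ortho fluorines are equivalent so one product results, and dilution suppresses intermolecular attack on the para fluoride. Carbonate in dry DMF is too weak a nucleophile to cleave the diketone or the ester, and the surviving 5‑ and 7‑fluorides stay activated by the C4 carbonyl for steps 6 and 7.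

**Step 6**
Reactants: 11 the 5,7‑difluoroflavone
Product: 12 methyl 4‑{2‑(benzyloxy)‑4‑[3‑(benzyloxy)‑5‑fluoro‑7‑methoxy‑4‑oxo‑4H‑chromen‑2‑yl]phenoxy}‑3‑methoxybenzoate
Conditions: NaOMe (1.05 equiv), MeOH–THF, 0 °C
Reagents that add atoms: sodium methoxide, C[O-].[Na+]
Why: SNAr in which one equivalent of hydrogen‑bonded, non‑chelated methoxide should take the 7‑fluoride para to the C4 carbonyl in preference to the 5‑fluoride peri to the carbonyl oxygen, while the methyl ester is degenerate towards methoxide.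

**Step 7**
Reactants: 12 the 5‑fluoro‑7‑methoxyflavone
Product: 14 4‑{2‑(benzyloxy)‑4‑[3,5‑bis(benzyloxy)‑7‑methoxy‑4‑oxo‑4H‑chromen‑2‑yl]phenoxy}‑3‑methoxybenzoic acid, via benzyl ester 13 (not isolated)
Conditions: BnOH (excess), NaH, THF, 0 → 55 °C; then H2O, 55 °C; aq. HCl
Reagents that add atoms: benzyl alcohol, OCc1ccccc1; water, O
Why: SNAr of the remaining 5‑fluoride ortho to the C4 carbonyl by sodium benzyl alkoxide (sodium chelation to the carbonyl helps in THF) with concurrent transesterification to 13, then ester saponification by the hydroxide formed on adding water, so a single acid is isolated whatever the ester composition.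

**Step 8**
Reactants: 14 the benzoic acid; 7 2‑(benzyloxy)‑1‑(2,4,6‑trifluorophenyl)ethan‑1‑one (1.2 equiv)
Product: 17 2‑(benzyloxy)‑1‑(4‑{2‑(benzyloxy)‑4‑[3,5‑bis(benzyloxy)‑7‑methoxy‑4‑oxo‑4H‑chromen‑2‑yl]phenoxy}‑3‑methoxyphenyl)‑3‑(2,4,6‑trifluorophenyl)propane‑1,3‑dione (racemic), via acyl chloride 15 (not isolated), via bromomagnesium enolate 16 (not isolated)
Conditions: 1‑chloro‑N,N,2‑trimethylprop‑1‑en‑1‑amine, CH2Cl2, rt; then 7, MgBr2·OEt2 (2.5 equiv), i‑Pr2NEt (3 equiv), CH2Cl2, 0 °C → rt; aq. HCl work‑up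
Reagents that add atoms: none
Why: Neutral acid‑chloride formation is followed by soft enolisation, in which MgBr2 chelates the α‑benzyloxy ketone so that the hindered amine can deprotonate it, and the chelated magnesium enolate undergoes Claisen‑type C‑acylation by the aroyl chloride to the 1,3‑diketone; the excess amine and magnesium salt hold the more acidic product as its chelate until the acidic work‑up, and the tertiary amine is too hindered to displace an aryl fluoride.

**Step 9**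
Reactants: 17 the second 2‑benzyloxy‑1‑(2,4,6‑trifluorophenyl)‑1,3‑diketone
Product: 18 3,5‑bis(benzyloxy)‑2‑(3‑(benzyloxy)‑4‑{4‑[3‑(benzyloxy)‑5,7‑difluoro‑4‑oxo‑4H‑chromen‑2‑yl]‑2‑methoxyphenoxy}phenyl)‑7‑methoxy‑4H‑chromen‑4‑one
Conditions: K2CO3, dry DMF, rt → 50 °C
Reagents that add atoms: none
Why: The same intramolecular SNAr of a diketone enolate oxygen on an ortho fluoride as in step 5 closes ring C of unit 2, and the finished unit‑1 flavonol ether is inert to carbonate.

**Step 10**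
Reactants: 18 the bis‑flavone with a 5,7‑difluoro ring A in unit 2
Product: 19 3,5‑bis(benzyloxy)‑2‑(3‑(benzyloxy)‑4‑{2‑methoxy‑4‑[3,5,7‑tris(benzyloxy)‑4‑oxo‑4H‑chromen‑2‑yl]phenoxy}phenyl)‑7‑methoxy‑4H‑chromen‑4‑one
Conditions: BnOH (excess), NaH, THF, 0 → 60 °C
Reagents that add atoms: benzyl alcohol, OCc1ccccc1
Why: Twofold SNAr by benzyl alkoxide, first at the para 7‑fluoride and then at the ortho 5‑fluoride, both activated by the C4 carbonyl; THF is used instead of an amide solvent so that no amine nucleophile is generated.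

**Step 11**
Reactants: 19 the hexabenzyl ether
Product: 20 3,5‑dihydroxy‑2‑{3‑hydroxy‑4‑[2‑methoxy‑4‑(3,5,7‑trihydroxy‑4‑oxo‑4H‑chromen‑2‑yl)phenoxy]phenyl}‑7‑methoxy‑4H‑chromen‑4‑one (CNP0190193.0)
Conditions: H2 (1 atm), Pd/C, THF–MeOH, rt
Reagents that add atoms: none
Why: Catalytic hydrogenolysis of six benzyl ethers, which leaves the aryl methyl ethers, the diaryl ether and the tetrasubstituted vinylogous‑ester C2=C3 bonds of both flavonols intact.

**Compound list**
1 | methyl vanillate (methyl 4‑hydroxy‑3‑methoxybenzoate) | COC(=O)c1ccc(O)c(OC)c1 | starting material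
2 | 3‑(benzyloxy)‑4‑fluorobenzaldehyde | O=Cc1ccc(F)c(OCc2ccccc2)c1 | starting material
3 | methyl 4‑[2‑(benzyloxy)‑4‑formylphenoxy]‑3‑methoxybenzoate | COC(=O)c1ccc(Oc2ccc(C=O)cc2OCc2ccccc2)c(OC)c1 | intermediate
4 | 1,3,5‑trifluorobenzene | Fc1cc(F)cc(F)c1 | starting material
5 | 2‑(benzyloxy)‑N‑methoxy‑N‑methylacetamide | CON(C)C(=O)COCc1ccccc1 | starting material
6 | (2,4,6‑trifluorophenyl)lithium | [Li]c1c(F)cc(F)cc1F | intermediate (not isolated)
7 | 2‑(benzyloxy)‑1‑(2,4,6‑trifluorophenyl)ethan‑1‑one | O=C(COCc1ccccc1)c1c(F)cc(F)cc1F | intermediate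
8 | lithium (Z)‑2‑(benzyloxy)‑1‑(2,4,6‑trifluorophenyl)ethen‑1‑olate | [Li]O/C(=C\OCc1ccccc1)c1c(F)cc(F)cc1F | intermediate (not isolated)
9 | aldol adduct, racemic diastereomer mixture | COC(=O)c1ccc(Oc2ccc(C(O)C(OCc3ccccc3)C(=O)c3c(F)cc(F)cc3F)cc2OCc2ccccc2)c(OC)c1 | intermediate
10 | 2‑benzyloxy‑1,3‑diketone of unit 1, racemic | COC(=O)c1ccc(Oc2ccc(C(=O)C(OCc3ccccc3)C(=O)c3c(F)cc(F)cc3F)cc2OCc2ccccc2)c(OC)c1 | intermediate
11 | 3‑benzyloxy‑5,7‑difluoroflavone ester | COC(=O)c1ccc(Oc2ccc(-c3oc4cc(F)cc(F)c4c(=O)c3OCc3ccccc3)cc2OCc2ccccc2)c(OC)c1 | intermediate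
12 | 3‑benzyloxy‑5‑fluoro‑7‑methoxyflavone ester | COC(=O)c1ccc(Oc2ccc(-c3oc4cc(OC)cc(F)c4c(=O)c3OCc3ccccc3)cc2OCc2ccccc2)c(OC)c1 | intermediate
13 | benzyl 4‑{2‑(benzyloxy)‑4‑[3,5‑bis(benzyloxy)‑7‑methoxy‑4‑oxo‑4H‑chromen‑2‑yl]phenoxy}‑3‑methoxybenzoate | COc1cc(OCc2ccccc2)c2c(=O)c(OCc3ccccc3)c(-c3ccc(Oc4ccc(C(=O)OCc5ccccc5)cc4OC)c(OCc4ccccc4)c3)oc2c1 | intermediate (not isolated)
14 | 4‑{2‑(benzyloxy)‑4‑[3,5‑bis(benzyloxy)‑7‑methoxy‑4‑oxo‑4H‑chromen‑2‑yl]phenoxy}‑3‑methoxybenzoic acid | COc1cc(OCc2ccccc2)c2c(=O)c(OCc3ccccc3)c(-c3ccc(Oc4ccc(C(O)=O)cc4OC)c(OCc4ccccc4)c3)oc2c1 | intermediate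
15 | acyl chloride of 14 | COc1cc(OCc2ccccc2)c2c(=O)c(OCc3ccccc3)c(-c3ccc(Oc4ccc(C(=O)Cl)cc4OC)c(OCc4ccccc4)c3)oc2c1 | intermediate (not isolated)
16 | bromomagnesium (Z)‑2‑(benzyloxy)‑1‑(2,4,6‑trifluorophenyl)ethen‑1‑olate | Br[Mg]O/C(=C\OCc1ccccc1)c1c(F)cc(F)cc1F | intermediate (not isolated)
17 | 2‑benzyloxy‑1,3‑diketone of unit 2, racemic | COc1cc(OCc2ccccc2)c2c(=O)c(OCc3ccccc3)c(-c3ccc(Oc4ccc(C(=O)C(OCc5ccccc5)C(=O)c5c(F)cc(F)cc5F)cc4OC)c(OCc4ccccc4)c3)oc2c1 | intermediate
18 | bis‑flavone with 5,7‑difluoro ring A in unit 2 | COc1cc(OCc2ccccc2)c2c(=O)c(OCc3ccccc3)c(-c3ccc(Oc4ccc(-c5oc6cc(F)cc(F)c6c(=O)c5OCc5ccccc5)cc4OC)c(OCc4ccccc4)c3)oc2c1 | intermediate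
19 | hexabenzyl ether of the target | COc1cc(OCc2ccccc2)c2c(=O)c(OCc3ccccc3)c(-c3ccc(Oc4ccc(-c5oc6cc(OCc7ccccc7)cc(OCc7ccccc7)c6c(=O)c5OCc5ccccc5)cc4OC)c(OCc4ccccc4)c3)oc2c1 | intermediate
20 | CNP0190193.0 | COc1cc(O)c2c(=O)c(O)c(-c3ccc(Oc4ccc(-c5oc6cc(O)cc(O)c6c(=O)c5O)cc4OC)c(O)c3)oc2c1 | target

**Count and risks**
Total: 11 steps. Longest linear sequence: 10 steps (1, 3–11, or 2–11).

Step 6. The hazard is loss of regiocontrol: methoxide may attack the peri 5‑position alongside the para 7‑position, or substitute twice. The fallback sets out from 11. Excess NaOMe in MeOH–THF at 60 °C replaces both fluorides to give the 5,7‑dimethoxyflavone ester F1. BCl3 in CH2Cl2 (−78 → 0 °C) then removes the two benzyl ethers and, through chelation to the C4 carbonyl, only the 5‑methyl ether, giving the 3,5,3′‑triol ester F2 with the 7‑OMe intact. BnBr/K2CO3 in DMF at 60 °C re‑benzylates the three hydroxyls to the tribenzyl methyl ester F3, and LiOH in THF–H2O returns the route at acid 14.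

Step 8. The hazards are incomplete soft enolisation of the α‑benzyloxy ketone, O‑acylation of the enolate and loss of the acyl chloride to moisture before it is intercepted. The fallback sets out from 14 and closes ring C of unit 2 by the Baker–Venkataraman route. Phloroglucinol is acylated with benzyloxyacetonitrile under Hoesch conditions (HCl, ZnCl2, Et2O; then hot water) to 2‑(benzyloxy)‑1‑(2,4,6‑trihydroxyphenyl)ethan‑1‑one F4. Two equivalents of BnBr with K2CO3 convert it into the hydrogen‑bonded monophenol 2‑(benzyloxy)‑1‑[2,4‑bis(benzyloxy)‑6‑hydroxyphenyl]ethan‑1‑one F5. Acid 14 is esterified with F5 (EDC·HCl, DMAP, CH2Cl2) to the aryl ester F6. LiN(SiMe3)2 in THF brings about the acyl shift to the 1‑(2‑hydroxyaryl)‑1,3‑diketone F7, and cyclodehydration (catalytic TsOH, toluene, 80 °C) gives hexabenzyl ether 19, where the route is rejoined; steps 8–10 are bypassed.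

Step 10. The hazards are stalling at the hindered peri 5‑fluoride after the first substitution and opening of a pyranone by excess alkoxide at the temperature required. The fallback sets out from 18. One equivalent of benzyl alkoxide (BnOH, NaH, THF, 0 °C → rt) replaces only the 7‑fluoride, giving the 7‑benzyloxy‑5‑fluoro compound F8. The 5‑fluoride is then exchanged with a hydroxide surrogate under carbonate conditions ((E)‑benzaldoxime, Cs2CO3, DMSO, 70 °C), where the O‑aryl oxime fragments to the phenoxide and benzonitrile, giving the 5‑hydroxy compound F9. Because a free 5‑OH is the final state, F9 is hydrogenolysed under the conditions of step 11 directly to target 20.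

**Further compounds**
F1 | step 6 | methyl 4‑{2‑(benzyloxy)‑4‑[3‑(benzyloxy)‑5,7‑dimethoxy‑4‑oxo‑4H‑chromen‑2‑yl]phenoxy}‑3‑methoxybenzoate | COC(=O)c1ccc(Oc2ccc(-c3oc4cc(OC)cc(OC)c4c(=O)c3OCc3ccccc3)cc2OCc2ccccc2)c(OC)c1
F2 | step 6 | methyl 4‑[4‑(3,5‑dihydroxy‑7‑methoxy‑4‑oxo‑4H‑chromen‑2‑yl)‑2‑hydroxyphenoxy]‑3‑methoxybenzoate | COC(=O)c1ccc(Oc2ccc(-c3oc4cc(OC)cc(O)c4c(=O)c3O)cc2O)c(OC)c1
F3 | step 6 | methyl 4‑{2‑(benzyloxy)‑4‑[3,5‑bis(benzyloxy)‑7‑methoxy‑4‑oxo‑4H‑chromen‑2‑yl]phenoxy}‑3‑methoxybenzoate | COC(=O)c1ccc(Oc2ccc(-c3oc4cc(OC)cc(OCc5ccccc5)c4c(=O)c3OCc3ccccc3)cc2OCc2ccccc2)c(OC)c1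
F4 | step 8 | 2‑(benzyloxy)‑1‑(2,4,6‑trihydroxyphenyl)ethan‑1‑one | O=C(COCc1ccccc1)c1c(O)cc(O)cc1O
F5 | step 8 | 2‑(benzyloxy)‑1‑[2,4‑bis(benzyloxy)‑6‑hydroxyphenyl]ethan‑1‑one | O=C(COCc1ccccc1)c1c(O)cc(OCc2ccccc2)cc1OCc1ccccc1
F6 | step 8 | 3,5‑bis(benzyloxy)‑2‑[2‑(benzyloxy)acetyl]phenyl ester of acid 14 | COc1cc(OCc2ccccc2)c2c(=O)c(OCc3ccccc3)c(-c3ccc(Oc4ccc(C(=O)Oc5cc(OCc6ccccc6)cc(OCc6ccccc6)c5C(=O)COCc5ccccc5)cc4OC)c(OCc4ccccc4)c3)oc2c1
F7 | step 8 | 1‑[2,4‑bis(benzyloxy)‑6‑hydroxyphenyl]‑2‑(benzyloxy)‑3‑aryl‑propane‑1,3‑dione (aryl as in 17), racemic | COc1cc(OCc2ccccc2)c2c(=O)c(OCc3ccccc3)c(-c3ccc(Oc4ccc(C(=O)C(OCc5ccccc5)C(=O)c5c(O)cc(OCc6ccccc6)cc5OCc5ccccc5)cc4OC)c(OCc4ccccc4)c3)oc2c1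
F8 | step 10 | analogue of 19 with 5‑fluoro in unit 2 | COc1cc(OCc2ccccc2)c2c(=O)c(OCc3ccccc3)c(-c3ccc(Oc4ccc(-c5oc6cc(OCc7ccccc7)cc(F)c6c(=O)c5OCc5ccccc5)cc4OC)c(OCc4ccccc4)c3)oc2c1
F9 | step 10 | analogue of 19 with free 5‑hydroxy in unit 2 | COc1cc(OCc2ccccc2)c2c(=O)c(OCc3ccccc3)c(-c3ccc(Oc4ccc(-c5oc6cc(OCc7ccccc7)cc(O)c6c(=O)c5OCc5ccccc5)cc4OC)c(OCc4ccccc4)c3)oc2c1
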